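**Retrosynthetic overview**

1. Target 18 ⇐ triol aldehyde 15 (catechol masked as a boronate, O-sulfation of the C6′ phenol) ⇐ 13 (MOM removal) ⇐ styrene 11 (ortho-lithiation and formylation at C5′).
2. Key disconnection: the C11–C1′ bond, made together with the C9=C11 alkene, from aldehyde 5 and aryl bromide 8. Both carbons are acceptors; C11 is made the donor (aldehyde → N-tosylhydrazone → diazo/carbene carbon) and joined under palladium catalysis.
3. 5 ⇐ enal 4 (α-face hydrogenation sets C8) ⇐ allylic alcohol 3 (oxidative 1,3-transposition) ⇐ methyl ketone 2 (photochemical chain cleavage) ⇐ (−)-sclareol 1.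
4. 8 ⇐ 7 ⇐ benzene-1,2,4-triol 6 (MOM protection, bromination).
5. No ring is formed: the trans-decalin (rings A and B) comes intact from 1 and the arene from 6.

Assumption: the target is taken as the free aryl hydrogen sulfate as drawn; decalin carbons carry drimane numbers (C5, C8, C9, C10, C11) and arene carbons are C1′–C6′ (C1′ bears C11, C5′ the formyl group, C6′ the sulfate).

**Route**

Step 1
Reactants: 1 (−)-sclareol [(13R)-labd-14-ene-8α,13-diol]
Product: 2 4-[(1R,2R,4aS,8aS)-2-hydroxy-2,5,5,8a-tetramethyldecahydronaphthalen-1-yl]butan-2-one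
Conditions: OsO4 (2 mol %), NaIO4 (4 equiv), THF/H2O, 45 °C
Reagents that add atoms: none
Why: Lemieux–Johnson oxidation, in which catalytic OsO4 dihydroxylates the vinyl group and NaIO4 cleaves first the 14,15-diol and then the resulting 13-hydroxy-14-aldehyde, so the side chain is cut back to the C13 methyl ketone while the ring stereocentres are untouched.

Step 2
Reactants: 2 4-[(1R,2R,4aS,8aS)-2-hydroxy-2,5,5,8a-tetramethyldecahydronaphthalen-1-yl]butan-2-one
Product: 3 (2R,4aS,8aS)-2,5,5,8a-tetramethyl-1-methylidenedecahydronaphthalen-2-ol (drim-9(11)-en-8α-ol)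
Conditions: hν (medium-pressure Hg lamp, Pyrex filter), degassed hexane, rt
Reagents that add atoms: none
Why: Norrish type 2 cleavage, in which the excited methyl ketone abstracts the tertiary γ-hydrogen at C9 through a six-membered transition state and the 1,4-biradical fragments into acetone enol and the exocyclic C9=C11 alkene, leaving C5, C8 and C10 unchanged.

Step 3
Reactants: 3 drim-9(11)-en-8α-ol
Product: 4 (4aS,8aS)-2,5,5,8a-tetramethyl-3,4,4a,5,6,7,8,8a-octahydronaphthalene-1-carbaldehyde (drim-8-en-11-al)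
Conditions: (C5H5NH)[CrO3Cl] (2.5 equiv), 4 Å MS, CH2Cl2, rt
Reagents that add atoms: pyridinium chlorochromate, [O-][Cr](=O)(=O)Cl.c1cc[nH+]cc1
Why: Babler–Dauben oxidative transposition, in which the tertiary allylic chromate ester undergoes a [3,3] shift to the primary C11 chromate that hexavalent chromium oxidises to the tetrasubstituted enal; the C8 centre is erased here on purpose and reset in step 4.

Step 4
Reactants: 4 drim-8-en-11-al
Product: 5 (1S,2S,4aS,8aS)-2,5,5,8a-tetramethyldecahydronaphthalene-1-carbaldehyde (8β-methyl-9β-formyl)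
Conditions: H2 (4 atm), Pd/C (10 wt %), EtOAc, rt
Reagents that add atoms: none
Why: Heterogeneous syn-hydrogenation of the conjugated C8=C9 bond occurs from the α-face because the β-face is screened by the axial C10 methyl group, so H-8 and H-9 arrive α and the 8β-methyl (8S) centre of the target is set (C9 becomes sp2 again in step 7).

Step 5
Reactants: 6 benzene-1,2,4-triol
Product: 7 1,2,4-tris(methoxymethoxy)benzene
Conditions: MOMCl (3.6 equiv), i-Pr2NEt (4.5 equiv), CH2Cl2/DMF, 0 °C → rt, Ar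
Reagents that add atoms: chloromethyl methyl ether, COCCl
Why: O-alkylation of the three phenols (Williamson-type acetal formation) gives ethers that withstand LiOtBu and n-BuLi and that act as ortho-directing groups in step 8.

Step 6
Reactants: 7 1,2,4-tris(methoxymethoxy)benzene
Product: 8 1-bromo-2,4,5-tris(methoxymethoxy)benzene
Conditions: NBS (1.05 equiv), MeCN, 0 °C
Reagents that add atoms: N-bromosuccinimide, O=C1CCC(=O)N1Br
Why: Electrophilic aromatic bromination goes to C5 of 7, the only free position that is para to one alkoxy group and ortho to another without lying between two substituents.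

Step 7
Reactants: 5 (1S,2S,4aS,8aS)-2,5,5,8a-tetramethyldecahydronaphthalene-1-carbaldehyde; 8 1-bromo-2,4,5-tris(methoxymethoxy)benzene
Product: 11 1-{(E)-[(2S,4aS,8aS)-2,5,5,8a-tetramethyloctahydronaphthalen-1(2H)-ylidene]methyl}-2,4,5-tris(methoxymethoxy)benzene, via N-tosylhydrazone 9 (not isolated), via diazoalkane 10 (not isolated)
Conditions: TsNHNH2 (1.1 equiv), 1,4-dioxane, 70 °C; then 8 (1.0 equiv), Pd2(dba)3 (2.5 mol %), XPhos (10 mol %), LiOtBu (2.5 equiv), 100 °C
Reagents that add atoms: none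
Why: Barluenga-type palladium carbene cross-coupling with reversed polarity at the aldehyde carbon: C11, normally an acceptor, becomes through hydrazone 9 and Bamford–Stevens elimination the nucleophilic diazo carbon of 10, which is captured by the arylpalladium bromide formed from zerovalent palladium and the likewise electrophilic C–Br carbon of 8, so that aryl migration to the carbene carbon and syn β-hydride elimination of H-9 create the C11–C1′ bond and the C9=C11 alkene in one operation; the E geometry is expected from aryl migration anti to the quaternary C10 and from the much lower allylic strain of an aryl group cis to C8–H than cis to C10, and the 8S centre is not touched.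

Step 8
Reactants: 11 1-{(E)-[(2S,4aS,8aS)-2,5,5,8a-tetramethyloctahydronaphthalen-1(2H)-ylidene]methyl}-2,4,5-tris(methoxymethoxy)benzene
Product: 13 2,3,6-tris(methoxymethoxy)-5-{(E)-[(2S,4aS,8aS)-2,5,5,8a-tetramethyloctahydronaphthalen-1(2H)-ylidene]methyl}benzaldehyde, via aryllithium 12 (not isolated)
Conditions: n-BuLi (1.3 equiv), TMEDA, THF, 0 °C; DMF, −78 °C → rt; H2O
Reagents that add atoms: N,N-dimethylformamide, CN(C)C=O
Why: Directed ortho-metalation removes the C5′ proton, the only one flanked by two OMOM groups, and DMF formylates the aryllithium there, while the hindered trisubstituted styrene and the non-acidic C8–H are inert to n-BuLi.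

Step 9
Reactants: 13 2,3,6-tris(methoxymethoxy)-5-{(E)-[(2S,4aS,8aS)-2,5,5,8a-tetramethyloctahydronaphthalen-1(2H)-ylidene]methyl}benzaldehyde
Product: 15 2,3,6-trihydroxy-5-{(E)-[(2S,4aS,8aS)-2,5,5,8a-tetramethyloctahydronaphthalen-1(2H)-ylidene]methyl}benzaldehyde, via tris(trimethylsilyl) ether 14 (not isolated)
Conditions: Me3SiOTf (8 equiv), 2,2′-bipyridyl (12 equiv), CH2Cl2, 0 °C → rt; then H2O, rt, Ar
Reagents that add atoms: none
Why: Silyl triflate/2,2′-bipyridyl acetal cleavage turns aryl MOM ethers into aryl silyl ethers through N-(methoxymethyl)bipyridinium salts under buffered aprotic conditions and water then frees the phenols, so the electron-rich styrene with its ortho phenol never meets a strong Brønsted acid that would trigger spirocyclisation or E/Z scrambling.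

Step 10
Reactants: 15 2,3,6-trihydroxy-5-{(E)-[(2S,4aS,8aS)-2,5,5,8a-tetramethyloctahydronaphthalen-1(2H)-ylidene]methyl}benzaldehyde
Product: 18 2-formyl-3,4-dihydroxy-6-{(E)-[(2S,4aS,8aS)-2,5,5,8a-tetramethyloctahydronaphthalen-1(2H)-ylidene]methyl}phenyl hydrogen sulfate, via catechol phenylboronate 16 (not isolated), via boronate hydrogen sulfate 17 (not isolated)
Conditions: PhB(OH)2 (1.05 equiv), 4 Å MS, pyridine, rt, Ar; SO3·pyridine (4 equiv), 40 °C; H2O; C18 chromatography; H+-form sulfonic acid resin, MeOH/H2O, 0 °C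
Reagents that add atoms: sulfur trioxide pyridine complex, O=S(=O)=O.c1ccncc1
Why: Transient boronate protection followed by O-sulfation: phenylboronic acid ties up the C3′/C4′ catechol as a cyclic boronate so that SO3·pyridine can only sulfate the remaining C6′ phenol, and the boronate hydrolyses on aqueous work-up without affecting the base- and water-stable aryl sulfate.

**Compound list**

1 | (−)-sclareol, (13R)-labd-14-ene-8α,13-diol | C[C@@]1(O)CC[C@H]2C(C)(C)CCC[C@]2(C)[C@H]1CC[C@@](C)(O)C=C | starting material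
2 | 4-[(1R,2R,4aS,8aS)-2-hydroxy-2,5,5,8a-tetramethyldecahydronaphthalen-1-yl]butan-2-one | C[C@@]1(O)CC[C@H]2C(C)(C)CCC[C@]2(C)[C@H]1CCC(C)=O | intermediate
3 | (2R,4aS,8aS)-2,5,5,8a-tetramethyl-1-methylidenedecahydronaphthalen-2-ol (drim-9(11)-en-8α-ol) | C[C@@]1(O)CC[C@H]2C(C)(C)CCC[C@]2(C)C1=C | intermediate
4 | (4aS,8aS)-2,5,5,8a-tetramethyl-3,4,4a,5,6,7,8,8a-octahydronaphthalene-1-carbaldehyde (drim-8-en-11-al) | CC1=C(C=O)[C@@]2(C)CCCC(C)(C)[C@@H]2CC1 | intermediate
5 | (1S,2S,4aS,8aS)-2,5,5,8a-tetramethyldecahydronaphthalene-1-carbaldehyde (5α-H, 8β-methyl, 9β-formyl, 10β-methyl) | C[C@H]1CC[C@H]2C(C)(C)CCC[C@]2(C)[C@H]1C=O | intermediate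
6 | benzene-1,2,4-triol | Oc1ccc(O)c(O)c1 | starting material
7 | 1,2,4-tris(methoxymethoxy)benzene | COCOc1ccc(OCOC)c(OCOC)c1 | intermediate
8 | 1-bromo-2,4,5-tris(methoxymethoxy)benzene | COCOc1cc(OCOC)c(OCOC)cc1Br | intermediate
9 | N′-{(E)-[(1S,2S,4aS,8aS)-2,5,5,8a-tetramethyldecahydronaphthalen-1-yl]methylidene}-4-methylbenzenesulfonohydrazide | C[C@H]1CC[C@H]2C(C)(C)CCC[C@]2(C)[C@H]1/C=N/NS(=O)(=O)c1ccc(C)cc1 | intermediate
10 | (1S,2S,4aS,8aS)-1-(diazomethyl)-2,5,5,8a-tetramethyldecahydronaphthalene | C[C@H]1CC[C@H]2C(C)(C)CCC[C@]2(C)[C@H]1C=[N+]=[N-] | intermediate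
11 | 1-{(E)-[(2S,4aS,8aS)-2,5,5,8a-tetramethyloctahydronaphthalen-1(2H)-ylidene]methyl}-2,4,5-tris(methoxymethoxy)benzene | C[C@H]1CC[C@H]2C(C)(C)CCC[C@]2(C)/C1=C/c1cc(OCOC)c(OCOC)cc1OCOC | intermediate
12 | {2,3,6-tris(methoxymethoxy)-5-[(E)-((2S,4aS,8aS)-2,5,5,8a-tetramethyloctahydronaphthalen-1(2H)-ylidene)methyl]phenyl}lithium | C[C@H]1CC[C@H]2C(C)(C)CCC[C@]2(C)/C1=C/c1cc(OCOC)c(OCOC)c([Li])c1OCOC | intermediate
13 | 2,3,6-tris(methoxymethoxy)-5-{(E)-[(2S,4aS,8aS)-2,5,5,8a-tetramethyloctahydronaphthalen-1(2H)-ylidene]methyl}benzaldehyde | C[C@H]1CC[C@H]2C(C)(C)CCC[C@]2(C)/C1=C/c1cc(OCOC)c(OCOC)c(C=O)c1OCOC | intermediate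
14 | 5-{(E)-[(2S,4aS,8aS)-2,5,5,8a-tetramethyloctahydronaphthalen-1(2H)-ylidene]methyl}-2,3,6-tris(trimethylsilyloxy)benzaldehyde | C[C@H]1CC[C@H]2C(C)(C)CCC[C@]2(C)/C1=C/c1cc(O[Si](C)(C)C)c(O[Si](C)(C)C)c(C=O)c1O[Si](C)(C)C | intermediate
15 | 2,3,6-trihydroxy-5-{(E)-[(2S,4aS,8aS)-2,5,5,8a-tetramethyloctahydronaphthalen-1(2H)-ylidene]methyl}benzaldehyde | C[C@H]1CC[C@H]2C(C)(C)CCC[C@]2(C)/C1=C/c1cc(O)c(O)c(C=O)c1O | intermediate
16 | cyclic O3′,O4′-phenylboronate of 15 (2-phenyl-1,3,2-benzodioxaborole, C6′–OH free) | C[C@H]1CC[C@H]2C(C)(C)CCC[C@]2(C)/C1=C/c1cc2OB(c3ccccc3)Oc2c(C=O)c1O | intermediate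
17 | C6′ hydrogen sulfate of boronate 16 | C[C@H]1CC[C@H]2C(C)(C)CCC[C@]2(C)/C1=C/c1cc2OB(c3ccccc3)Oc2c(C=O)c1OS(=O)(=O)O | intermediate
18 | 2-formyl-3,4-dihydroxy-6-{(E)-[(2S,4aS,8aS)-2,5,5,8a-tetramethyloctahydronaphthalen-1(2H)-ylidene]methyl}phenyl hydrogen sulfate | C[C@H]1CC[C@H]2C(C)(C)CCC[C@]2(C)/C1=C/c1cc(O)c(O)c(C=O)c1OS(=O)(=O)O | target

**Step count and risks**

Total steps: 10. Longest linear sequence: 8 (steps 1–4 and 7–10, from 1).

The three steps most likely to fail:

Step 7 (carbene cross-coupling). The risks are a poor E/Z ratio, Bamford–Stevens alkene formation from the hindered diazoalkane, and alkene migration by palladium hydride. The fallback sets out from 5 and keeps C11 as the donor. Condensation with N2H4·H2O gives the N-unsubstituted (E)-hydrazone F3. This serves as an alkyl carbanion equivalent in a denitrogenative cross-coupling with 8 (Ni(cod)2, PMe3, DBU, THF, 60 °C) to give the saturated 1-{[(1S,2S,4aS,8aR)-2,5,5,8a-tetramethyldecahydronaphthalen-1-yl]methyl}-2,4,5-tris(methoxymethoxy)benzene F4. Benzylic dehydrogenation of this electron-rich arylalkane with DDQ (CH2Cl2, 0 °C) then introduces the C9=C11 bond under thermodynamic control, in favour of the E isomer, and comes back to the route at 11.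

Step 4 (hydrogenation of a tetrasubstituted enal). The risks are low reactivity and over-reduction of the aldehyde. The fallback sets out from 4. Luche reduction (NaBH4, CeCl3·7H2O, MeOH, 0 °C) gives the allylic alcohol drim-8-en-11-ol F1. Hydroxyl-directed hydrogenation with [Ir(cod)(PCy3)(py)]PF6 (H2, CH2Cl2), a catalyst that reduces tetrasubstituted alkenes and is again confined to the α-face, gives the saturated alcohol [(1S,2S,4aS,8aS)-2,5,5,8a-tetramethyldecahydronaphthalen-1-yl]methanol F2. Dess–Martin oxidation then comes back to the route at 5.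

Step 10 (site-selective sulfation). The risks are a boronate that does not hold during sulfation, or sulfation at a catechol oxygen. The fallback sets out from 15. 1,1′-Carbonyldiimidazole (1.05 equiv, THF, 0 °C) closes a five-membered cyclic carbonate on the catechol only, giving the isolable O3′,O4′-carbonate F5. SO3·NMe3/Et3N (DMF, 40 °C) sulfates the remaining phenol to the carbonate hydrogen sulfate F6. Aqueous NaHCO3/MeOH hydrolyses the carbonate without touching the aryl sulfate, and acidic resin treatment as in step 10 comes back to the route at 18.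

**Further compounds**

F1 | step 4 | [(4aS,8aS)-2,5,5,8a-tetramethyl-3,4,4a,5,6,7,8,8a-octahydronaphthalen-1-yl]methanol (drim-8-en-11-ol) | CC1=C(CO)[C@@]2(C)CCCC(C)(C)[C@@H]2CC1
F2 | step 4 | [(1S,2S,4aS,8aS)-2,5,5,8a-tetramethyldecahydronaphthalen-1-yl]methanol | C[C@H]1CC[C@H]2C(C)(C)CCC[C@]2(C)[C@H]1CO
F3 | step 7 | (E)-{[(1S,2S,4aS,8aS)-2,5,5,8a-tetramethyldecahydronaphthalen-1-yl]methylidene}hydrazine | C[C@H]1CC[C@H]2C(C)(C)CCC[C@]2(C)[C@H]1/C=N/N
F4 | step 7 | 1-{[(1S,2S,4aS,8aR)-2,5,5,8a-tetramethyldecahydronaphthalen-1-yl]methyl}-2,4,5-tris(methoxymethoxy)benzene | C[C@H]1CC[C@H]2C(C)(C)CCC[C@]2(C)[C@H]1Cc1cc(OCOC)c(OCOC)cc1OCOC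
F5 | step 10 | cyclic O3′,O4′-carbonate of 15 (1,3-benzodioxol-2-one, C6′–OH free) | C[C@H]1CC[C@H]2C(C)(C)CCC[C@]2(C)/C1=C/c1cc2OC(=O)Oc2c(C=O)c1O
F6 | step 10 | C6′ hydrogen sulfate of carbonate F5 | C[C@H]1CC[C@H]2C(C)(C)CCC[C@]2(C)/C1=C/c1cc2OC(=O)Oc2c(C=O)c1OS(=O)(=O)O
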